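**Plan**
- Numbering and key feature: C1 sits on the methoxy-bearing ring A and C14 on the dihydroxy ring B. C8=C9 is the only functionalised part of the tether. It lies between a straight (CH2)7 arm (C1–C7) and a straight (CH2)5 arm (C10–C14), so C8 and C9 can both come from acetylene.
- Cuts: first the three O–CH2OMe protecting bonds, then C8=C9 back to C8≡C9, then C7–C8 and C9–C10 together, and last ring A–C1 and ring B–C14.
- Forward: both rings are bought and no ring is made. Each arm is attached to its ring by Sonogashira coupling, saturated and brominated. The ring A arm and then the ring B arm are joined to acetylene in one flask.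
- Stereochemistry: there is no stereocentre. The E alkene arises from Na/NH3 trans reduction of the C8≡C9 alkyne, and the acetals are removed with acid afterwards.

Key step: step 9

Assumption: the E geometry at C8=C9 is the only stereochemical issue, and the two bromophenols, the two alkynols and acetylene gas are taken as purchasable.

**Step 1**
Reactants: 1 3-bromo-5-methoxyphenol
Product: 2 1-bromo-3-methoxy-5-(methoxymethoxy)benzene
Conditions: NaH (1.2 equiv), MOMCl (1.2 equiv), DMF, 0 °C → rt
Reagents that add atoms: chloromethyl methyl ether (MOMCl), COCCl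
Why: Williamson-type O-alkylation, in which the sodium phenoxide attacks the highly electrophilic α-chloro ether to give the methoxymethyl acetal while the aryl bromide and the methyl ether are untouched.

**Step 2**
Reactants: 2 1-bromo-3-methoxy-5-(methoxymethoxy)benzene; 3 hept-6-yn-1-ol
Product: 4 7-[3-methoxy-5-(methoxymethoxy)phenyl]hept-6-yn-1-ol
Conditions: PdCl2(PPh3)2 (3 mol %), CuI (6 mol %), Et3N (degassed), 80 °C
Reagents that add atoms: none
Why: Sonogashira coupling, in which zerovalent palladium inserts into the C–Br bond (both oxygen substituents are meta and do not donate into that carbon), the copper acetylide of 3 transmetalates and reductive elimination forms the ring A–C1 bond with the free primary alcohol tolerated.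

**Step 3**
Reactants: 4 7-[3-methoxy-5-(methoxymethoxy)phenyl]hept-6-yn-1-ol
Product: 5 7-[3-methoxy-5-(methoxymethoxy)phenyl]heptan-1-ol
Conditions: H2 (1 atm), 10% Pd/C, EtOAc, rt
Reagents that add atoms: none
Why: Heterogeneous catalytic hydrogenation saturates the aryl alkyne, while arene, methyl ether and acetal are inert in a neutral aprotic solvent and no hydrogenolysable benzylic C–O bond is present.

**Step 4**
Reactants: 5 7-[3-methoxy-5-(methoxymethoxy)phenyl]heptan-1-ol
Product: 6 1-(7-bromoheptyl)-3-methoxy-5-(methoxymethoxy)benzene
Conditions: CBr4 (1.2 equiv), PPh3 (1.25 equiv), CH2Cl2, 0 °C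
Reagents that add atoms: carbon tetrabromide, BrC(Br)(Br)Br
Why: Appel reaction, in which the alkoxyphosphonium ion formed from PPh3, CBr4 and the primary alcohol is displaced by bromide in an SN2 step under essentially neutral conditions that the acid-labile acetal tolerates.

**Step 5**
Reactants: 7 5-bromoresorcinol (5-bromobenzene-1,3-diol)
Product: 8 1-bromo-3,5-bis(methoxymethoxy)benzene
Conditions: NaH (2.4 equiv), MOMCl (2.4 equiv), DMF, 0 °C → rt
Reagents that add atoms: chloromethyl methyl ether (MOMCl), COCCl
Why: Double Williamson-type O-alkylation with the α-chloro ether converts both equivalent phenoxides into methoxymethyl acetals, which removes every acidic proton that would later quench the organolithium reagents.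

**Step 6**
Reactants: 8 1-bromo-3,5-bis(methoxymethoxy)benzene; 9 pent-4-yn-1-ol
Product: 10 5-[3,5-bis(methoxymethoxy)phenyl]pent-4-yn-1-ol
Conditions: PdCl2(PPh3)2 (3 mol %), CuI (6 mol %), Et3N (degassed), 80 °C
Reagents that add atoms: none
Why: Sonogashira coupling, in which zerovalent palladium inserts into the C–Br bond meta to both acetal oxygens, the copper acetylide formed from 9, CuI and Et3N transmetalates and reductive elimination forms the ring B–C14 bond without protection of the alcohol.

**Step 7**
Reactants: 10 5-[3,5-bis(methoxymethoxy)phenyl]pent-4-yn-1-ol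
Product: 11 5-[3,5-bis(methoxymethoxy)phenyl]pentan-1-ol
Conditions: H2 (1 atm), 10% Pd/C, EtOAc, rt
Reagents that add atoms: none
Why: Heterogeneous catalytic hydrogenation adds two molecules of H2 to the conjugated alkyne to give the five-CH2 arm and leaves arene and acetals untouched under neutral conditions.

**Step 8**
Reactants: 11 5-[3,5-bis(methoxymethoxy)phenyl]pentan-1-ol
Product: 12 1-(5-bromopentyl)-3,5-bis(methoxymethoxy)benzene
Conditions: CBr4 (1.2 equiv), PPh3 (1.25 equiv), CH2Cl2, 0 °C
Reagents that add atoms: carbon tetrabromide, BrC(Br)(Br)Br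
Why: Appel reaction, in which activation of the primary alcohol as its alkoxyphosphonium ion and SN2 attack of bromide give the bromide without free acid, so both acetals should persist.

**Step 9**
Reactants: 6 1-(7-bromoheptyl)-3-methoxy-5-(methoxymethoxy)benzene; 13 acetylene; 12 1-(5-bromopentyl)-3,5-bis(methoxymethoxy)benzene
Product: 17 1-[3-methoxy-5-(methoxymethoxy)phenyl]-14-[3,5-bis(methoxymethoxy)phenyl]tetradec-8-yne, via lithium acetylide 14 (not isolated), via terminal alkyne of the ring A arm 15 (not isolated), via lithium alkynide of the ring A arm 16 (not isolated)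
Conditions: 13 (saturated THF solution), n-BuLi (1.25 equiv), THF, −78 °C; 6 (1.0 equiv), DMPU, −78 °C → rt, acetylene balloon; Ar sparge, rt; n-BuLi (0.75 equiv), −78 °C; 12 (1.0 equiv), NaI (0.1 equiv), −78 → 40 °C
Reagents that add atoms: none
Why: n-BuLi deprotonates acetylene once in an acetylene-saturated solution, 14 displaces bromide from 6 by SN2 (C7–C8 bond), and after the dissolved acetylene has been swept out 15 is lithiated to 16, which displaces bromide from 12 in the same way (C9–C10 bond). The closest known reaction type is the sequential one-flask alkylation of acetylene with two different primary halides in THF plus a dipolar aprotic cosolvent, routine in long-chain lipid and pheromone synthesis. No ring is closed and no stereocentre is formed, the linear alkyne merely being the handle for the later E geometry. The selectivity needed is the mixed A–B alkyne over the A–A and B–B alkynes: in the first stage free acetylene holds the proton-transfer equilibrium between 14 and 15 on the side of 15, so 6 meets only 14, and in the second stage argon sparging converts the small surplus of 14 into volatile acetylene at the expense of 15 (which becomes 16), so 12 meets only 16. Lithiation must occur at the alkyne C–H and not at the aryl C–H between the two oxygen substituents, which is secured by a gap of more than ten pKa units, by −78 °C and by limiting n-BuLi to two equivalents in total, any aryllithium being reprotonated by remaining 15. E2 loss of HBr should be a side path only, since each C–Br carbon is primary with an unhindered CH2 neighbour and no acidifying group nearby, and aryl methyl ethers and aryl acetals do not react with carbanions of this basicity.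

**Step 10**
Reactants: 17 1-[3-methoxy-5-(methoxymethoxy)phenyl]-14-[3,5-bis(methoxymethoxy)phenyl]tetradec-8-yne
Product: 18 (E)-1-[3-methoxy-5-(methoxymethoxy)phenyl]-14-[3,5-bis(methoxymethoxy)phenyl]tetradec-8-ene
Conditions: Na (3 equiv), NH3(l)/THF, −33 °C, no alcohol; then solid NH4Cl
Reagents that add atoms: none
Why: Dissolving-metal reduction of a dialkyl alkyne, in which stepwise electron transfer and protonation by ammonia pass through a vinyl radical and vinyl anion that adopt the less crowded trans geometry and so set the E C8=C9 bond, while without an added alcohol the electron-rich rings should not be reduced at a comparable rate.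

**Step 11**
Reactants: 18 (E)-1-[3-methoxy-5-(methoxymethoxy)phenyl]-14-[3,5-bis(methoxymethoxy)phenyl]tetradec-8-ene
Product: 19 5-[(E)-14-(3-hydroxy-5-methoxyphenyl)tetradec-6-en-1-yl]benzene-1,3-diol
Conditions: HCl (1.25 M in MeOH), 40 °C
Reagents that add atoms: none
Why: Acid-catalysed transacetalisation (methanolysis of methoxymethyl ethers), in which each protonated acetal releases its phenol and a methoxymethyl cation that the solvent captures as dimethoxymethane before it can attack the resorcinol rings, while the aryl methyl ether and the isolated E alkene are inert to dilute HCl.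

**Compound list**
1 | 3-bromo-5-methoxyphenol | COc1cc(O)cc(Br)c1 | starting material
2 | 1-bromo-3-methoxy-5-(methoxymethoxy)benzene | COCOc1cc(Br)cc(OC)c1 | intermediate
3 | hept-6-yn-1-ol | C#CCCCCCO | starting material
4 | 7-[3-methoxy-5-(methoxymethoxy)phenyl]hept-6-yn-1-ol | COCOc1cc(OC)cc(C#CCCCCCO)c1 | intermediate
5 | 7-[3-methoxy-5-(methoxymethoxy)phenyl]heptan-1-ol | COCOc1cc(OC)cc(CCCCCCCO)c1 | intermediate
6 | 1-(7-bromoheptyl)-3-methoxy-5-(methoxymethoxy)benzene | COc1cc(OCOC)cc(CCCCCCCBr)c1 | intermediate
7 | 5-bromoresorcinol | Oc1cc(O)cc(Br)c1 | starting material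
8 | 1-bromo-3,5-bis(methoxymethoxy)benzene | COCOc1cc(Br)cc(OCOC)c1 | intermediate
9 | pent-4-yn-1-ol | C#CCCCO | starting material
10 | 5-[3,5-bis(methoxymethoxy)phenyl]pent-4-yn-1-ol | COCOc1cc(C#CCCCO)cc(OCOC)c1 | intermediate
11 | 5-[3,5-bis(methoxymethoxy)phenyl]pentan-1-ol | COCOc1cc(CCCCCO)cc(OCOC)c1 | intermediate
12 | 1-(5-bromopentyl)-3,5-bis(methoxymethoxy)benzene | COCOc1cc(CCCCCBr)cc(OCOC)c1 | intermediate
13 | acetylene | C#C | starting material
14 | lithium acetylide | [Li]C#C | intermediate
15 | 1-methoxy-3-(methoxymethoxy)-5-(non-8-yn-1-yl)benzene | COc1cc(OCOC)cc(CCCCCCCC#C)c1 | intermediate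
16 | {9-[3-methoxy-5-(methoxymethoxy)phenyl]non-1-yn-1-yl}lithium | COc1cc(OCOC)cc(CCCCCCCC#C[Li])c1 | intermediate
17 | 1-[3-methoxy-5-(methoxymethoxy)phenyl]-14-[3,5-bis(methoxymethoxy)phenyl]tetradec-8-yne | COc1cc(OCOC)cc(CCCCCCCC#CCCCCCc2cc(OCOC)cc(OCOC)c2)c1 | intermediate
18 | (E)-1-[3-methoxy-5-(methoxymethoxy)phenyl]-14-[3,5-bis(methoxymethoxy)phenyl]tetradec-8-ene | COc1cc(OCOC)cc(CCCCCCC/C=C/CCCCCc2cc(OCOC)cc(OCOC)c2)c1 | intermediate
19 | 5-[(E)-14-(3-hydroxy-5-methoxyphenyl)tetradec-6-en-1-yl]benzene-1,3-diol | COc1cc(O)cc(CCCCCCC/C=C/CCCCCc2cc(O)cc(O)c2)c1 | target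

**Step count**
Total step count: 11.
Longest linear sequence: 7 steps (steps 1–4, 9, 10, 11). The ring B arm (steps 5–8) is equally long and runs in parallel.

**Steps most likely to fail**

**Step 9.**
- Risk: Proton exchange among the acetylide species, or incomplete removal of acetylene, may let a bromide meet the wrong nucleophile. Symmetrical coupling would then compete with the mixed coupling. The second displacement may also stall.
- Fallback: It sets out from 6 and replaces free acetylene by a singly masked acetylene, with isolation between the two bond formations.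
  - (Trimethylsilyl)acetylene (C#C[Si](C)(C)C) is lithiated with n-BuLi in THF at −78 °C to lithium (trimethylsilyl)acetylide F1.
  - F1 is alkylated with 6 in THF/DMPU to give trimethyl{9-[3-methoxy-5-(methoxymethoxy)phenyl]non-1-yn-1-yl}silane F2, whose second terminus cannot react.
  - K2CO3 in MeOH removes the silyl group and delivers 15, now isolated and purified.
  - n-BuLi converts 15 into 16, and alkylation with 12 brings the sequence back to the route at 17.

**Step 10.**
- Risk: The lipophilic alkyne may dissolve poorly in ammonia, so the reduction may stall. More metal or longer contact would then invite partial Birch reduction of the rings or reductive loss of aryl ether groups.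
- Fallback: It sets out from 17 and uses a catalytic trans addition instead of electron transfer.
  - [Cp*Ru(MeCN)3]PF6 (5 mol %) and (EtO)3SiH in CH2Cl2 at 0 °C → rt should add H and Si to opposite faces.
  - Two products are expected: (Z)-1-[3-methoxy-5-(methoxymethoxy)phenyl]-14-[3,5-bis(methoxymethoxy)phenyl]-8-(triethoxysilyl)tetradec-8-ene F3 and its regioisomer (Z)-1-[3-methoxy-5-(methoxymethoxy)phenyl]-14-[3,5-bis(methoxymethoxy)phenyl]-9-(triethoxysilyl)tetradec-8-ene F4.
  - The two need not be separated, because protodesilylation with AgF in THF/MeOH/H2O replaces silicon by hydrogen with retention. Both converge on 18, where the route is rejoined.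

**Step 6.**
- Risk: Oxidative addition into the oxygen-rich aryl bromide may be slow. Oxidative (Glaser-type) dimerisation of the alkynol may then consume the coupling partner.
- Fallback: It sets out from 8 and forms the ring B–C14 bond as an sp2–sp3 bond by B-alkyl Suzuki–Miyaura coupling.
  - Pent-4-en-1-ol (C=CCCCO) is treated with 9-BBN-H (2.2 equiv, THF, 0 °C → rt) to give 9-[5-(9-borabicyclo[3.3.1]nonan-9-yloxy)pentyl]-9-borabicyclo[3.3.1]nonane F5.
  - F5 is coupled in the same flask with 8 using PdCl2(dppf) (3 mol %) and aqueous NaOH in THF at 65 °C.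
  - The saturated alcohol 11 results directly, so 10 and the hydrogenation are bypassed.

**Further compounds**
F1 | step 9 | lithium (trimethylsilyl)acetylide | [Li]C#C[Si](C)(C)C
F2 | step 9 | trimethyl{9-[3-methoxy-5-(methoxymethoxy)phenyl]non-1-yn-1-yl}silane | COc1cc(OCOC)cc(CCCCCCCC#C[Si](C)(C)C)c1
F3 | step 10 | (Z)-1-[3-methoxy-5-(methoxymethoxy)phenyl]-14-[3,5-bis(methoxymethoxy)phenyl]-8-(triethoxysilyl)tetradec-8-ene | COc1cc(OCOC)cc(CCCCCCC/C([Si](OCC)(OCC)OCC)=C/CCCCCc2cc(OCOC)cc(OCOC)c2)c1
F4 | step 10 | (Z)-1-[3-methoxy-5-(methoxymethoxy)phenyl]-14-[3,5-bis(methoxymethoxy)phenyl]-9-(triethoxysilyl)tetradec-8-ene | COc1cc(OCOC)cc(CCCCCCC/C=C(/CCCCCc2cc(OCOC)cc(OCOC)c2)[Si](OCC)(OCC)OCC)c1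
F5 | step 6 | 9-[5-(9-borabicyclo[3.3.1]nonan-9-yloxy)pentyl]-9-borabicyclo[3.3.1]nonane | C(CCCCOB1C2CCCC1CCC2)B1C2CCCC1CCC2
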